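# Proposed total synthesis of CNP0329842.0 (21) by carbenoid O–H macrocyclisation on a dearomatised ring A

## The problem

Target 21 is a macrocyclic bis(bibenzyl): four benzene rings are tied into one 20-membered ring by two CH2CH2 bridges (A–D and B–C) and two diaryl ether oxygens (A–O–B and C–O–D). Ring A is the phenol ring whose ether oxygen is para to its CH2 arm, ring B is meta-disubstituted, ring C is para-disubstituted, and ring D is the phenol ring whose ether oxygen is meta to its CH2 arm. There is no stereocentre, so nothing has to be controlled stereochemically; the difficulties are regiochemistry and ring size. Each ether oxygen sits ortho to a free hydroxyl, and the two catechol-type rings differ only in where the bridge stands: para to the ether oxygen on ring A, para to the hydroxyl on ring D. The free phenols and the electron-rich aryl ethers do not tolerate oxidants or strong electrophiles, so one hydroxyl is best carried as a robust methyl ether and the other should appear only near the end. Closing the 20-membered ring is the central problem, because diaryl ether macrocyclisations of the Ullmann or SNAr kind are slow, hot and basic. The structure offers a way round this in ring A: OH at C1, OAr at C2 and the bridge at C5 is the pattern of a 2-oxygenated 5-substituted cyclohexane-1,3-dione, whose C2 can be made a carbenoid carbon by diazo transfer. That dione is symmetric about its C2–C5 axis, so an O–H insertion at C2 places the ether oxygen para to the bridge without any regiochemical choice, and either carbonyl can become the ring A hydroxyl.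

## Retrosynthesis

**21 from 20.** The O–CH3 bond of ring D is cut last. A methyl ether is the one phenol protecting group that should survive every earlier operation (base, hydride, hydrogenation, carbenoid, triflation, palladium), and BBr3 leaves diaryl ethers alone. Methyl ether 20 differs from the target by one carbon only.

**20 from 19, 18 and 17.** Ring A is taken back out of the aromatic state. Phenol 20 comes from 2-aryloxycyclohexenone 19 by loss of two hydrogens, 19 from enol triflate 18 by replacing C–OTf with C–H, and 18 from the enolised 2-aryloxy-1,3-dione 17. The neighbouring option is to aromatise 17 directly to a 2-aryloxyresorcinol. That was rejected because it creates two equivalent phenols on an electron-rich ring, one of which would then have to be removed statistically. In the dearomatised state the two oxygens are told apart for free, as enol and ketone. The forward steps ask for a clean O-triflation, a chemoselective hydrogenolysis and one dehydrogenation.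

**17 from 16 (key cut).** The O(ring B)–C2(ring A) bond is cut, which opens the 20-membered ring to the acyclic diazo dione 16 with a free ring B phenol. The same bond could be cut in aromatic form (Ullmann closure), or the C–O–D ether or a CH2–CH2 bridge could be opened instead. All of those closures are slow reactions, so oligomerisation gets its chance during the long exposure to base and heat. The carbenoid is generated irreversibly under neutral conditions and trapped within its short lifetime, without base or leaving group. The forward reaction must favour the single O–H bond over the arenes and ether oxygens of the chain.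

**16 from 15 and 14.** The C=N2 unit is removed (diazo transfer at the doubly activated C2 of dione 15). Dione 15 is traced to 14, in which the ring B phenol is a benzyl ether and the B–C bridge is still an E-stilbene. One hydrogenation then does both jobs. The stilbene is made E-selectively and carried as a single isomer, which saves a separate bridge reduction.

**14 from 9 and 10.** The carbocycle that will become ring A is cut at C4–C5 and C2–C3 of the dione. This is the retron of the classical malonate Michael addition–Claisen cyclisation–decarboxylation on enone 9 with diethyl malonate 10. Two C–C bonds and the whole ring A carbon skeleton arise in one flask from an open-chain enone.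

**9 from 7 and 8; 7 from 6.** The enone C=C is cut to aldehyde 7 and the stabilised acetonylidene ylide 8 (Wittig), and the aldehyde is taken back to methyl ester 6 (partial hydride reduction). This places the two-carbon spacer between ring D and C5 of the future ring A using a commercially available arylpropanoic acid.

**6 from 2 and 5.** The C–O–D ether is cut at O–C(ring C) to phenol 2 and aryl bromide 5. This diaryl ether is made early and intermolecularly on simple partners, where an Ullmann coupling is at its best. The ring D oxygen pattern (ether meta, hydroxyl para to the chain) is bought with the starting acid 1 and never has to be created.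

**5 from 3 and 4; 2 from 1.** The stilbene C=C is cut to phosphonate 3 and aldehyde 4 (Horner–Wadsworth–Emmons), and ester 2 comes from acid 1 by esterification. All five starting materials (1, 3, 4, 8, 10) are simple and commercially available.

## Roads not taken

**Alternative 1:** Ring D is built de novo and the macrocycle is closed afterwards. The cut goes through two C–C bonds of ring D. In the forward sense the ring C aryloxyacetone A2 and the ring A 2-alkylacrolein A3 undergo pyrrolidine-catalysed Michael addition and aldol condensation to a 6-aryloxy-4-alkylcyclohexenone, and iodine in DMSO dehydrogenates it to the open-chain 2-aryloxy-4-alkylphenol A1. Debenzylation, an intramolecular Ullmann closure of the ring A bromide onto the ring B phenol, and demethylation would follow.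
- Merits: the step is convergent, sets the ring D oxygen pattern unambiguously, and needs no copper for the C–O–D ether. The endgame after ring closure is a single demethylation, shorter than the four steps the chosen plan needs after its key step.
- Weak points: it solves the easy ether and leaves the hard problem, the 20-membered closure, to a hot, basic Ullmann reaction at a bromide flanked by a methoxy group. The benzyl ether must be removed in the presence of an aryl bromide, which rules out hydrogenolysis. Enamine formation in A2 can occur on either side of the ketone, A3 polymerises easily, and iodine may iodinate the electron-rich rings.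
- Comparison: the chosen plan pays for its mild, irreversible ring closure with a longer endgame, but it avoids the halogen/benzyl conflict and does not stake the macrocycle on an Ullmann closure.

**Alternative 2:** A Fries rearrangement across a catechol macrolactone. The cut is the C(ring D)–C(acyl) bond. The 20-membered aryl ester A5 (ring A arylacetic acid esterified with the ring D 2-aryloxyphenol) is ionised by TiCl4 or trifluoromethanesulfonic acid, and the tethered acylium re-attacks ring D para to oxygen. This gives the macrocyclic benzylic ketone A4 with the ring D hydroxyl set free.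
- Merits: all four rings come from aromatic feedstock, macrolactonisation is dependable, no protecting group is spent on the ring D hydroxyl, and the overall step count would probably be lower than in the chosen plan.
- Weak points: para-Fries migration is a dissociative process. An arylacetyl cation carrying a para-aryloxy group loses CO readily to a stabilised benzyl cation, which leads to benzylation instead of acylation. The free ortho position of ring D and the activated positions of rings B and C compete for the electrophile. The Lewis acid can cleave the ring A methyl ether, and the ketone of A4 must still be reduced to CH2.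
- Comparison: in the chosen plan the carbenoid carbon is the only electrophile and the phenol O–H its best trap, so site selectivity follows from the structure and does not depend on ion-pair behaviour. The price is the de novo construction of ring A.

**Alternative 3:** Anodic halophenol coupling closes the ring D ether. The cut is the O–C(ring D) bond. The seco-bisphenol A7 (ring D as a 2,6-dibromophenol, ring C as a 2,6-dichlorophenol, A–O–B ether already in place) is oxidised at the anode. The ring C phenol oxygen adds at a brominated ortho carbon of the oxidised ring D, and zinc in acetic acid re-aromatises to the trihalogenated macrocycle A6. Hydrodehalogenation and demethylation would complete the synthesis.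
- Merits: ring closure takes place at ambient temperature between two aromatic rings, the halogens dictate the position of the new ether, and only two steps follow the closure.
- Weak points: four halogens must be installed and three removed. The oxidation must select the dibromophenol over the dichlorophenol and over the electron-rich ring A aryl ether. Dimers and spirodienones are typical by-products of such oxidations, and the method needs electrochemical equipment and careful potential control.
- Comparison: the chosen plan is longer after the key step, but it carries no halogen ballast, uses no oxidant on a substrate full of electron-rich arenes, and releases only N2 in its ring closure.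

Key step: step 9

Assumption: the 20-membered ring of 21 is taken to be conformationally mobile, so no atropisomer needs to be controlled.

## Route

Step 1
Reactants: 1 3-(3-hydroxy-4-methoxyphenyl)propanoic acid
Product: 2 methyl 3-(3-hydroxy-4-methoxyphenyl)propanoate
Conditions: MeOH, H2SO4 (cat.), reflux
Reagents that add atoms: methanol, CO
Why: Fischer esterification; the phenol is not esterified under these conditions, and the methyl ester keeps the acid from consuming base or binding copper in step 3.

Step 2
Reactants: 3 diethyl (4-bromobenzyl)phosphonate; 4 3-(benzyloxy)benzaldehyde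
Product: 5 (E)-1-(benzyloxy)-3-[2-(4-bromophenyl)ethenyl]benzene
Conditions: KOtBu, THF, 0 °C to rt
Reagents that add atoms: none
Why: Horner–Wadsworth–Emmons olefination of a non-enolisable aryl aldehyde with a benzylic phosphonate anion, which should give the E-stilbene almost exclusively; aryl bromide and benzyl ether are inert to KOtBu at this temperature.

Step 3
Reactants: 2 methyl 3-(3-hydroxy-4-methoxyphenyl)propanoate; 5 (E)-1-(benzyloxy)-3-[2-(4-bromophenyl)ethenyl]benzene
Product: 6 methyl 3-[3-(4-{(E)-2-[3-(benzyloxy)phenyl]ethenyl}phenoxy)-4-methoxyphenyl]propanoate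
Conditions: CuI (10 mol %), N,N-dimethylglycine hydrochloride (30 mol %), Cs2CO3, 1,4-dioxane, 100 °C
Reagents that add atoms: none
Why: Ullmann-type diaryl ether synthesis with a monovalent copper/amino acid catalyst; the guaiacol-type phenoxide couples with the unhindered aryl bromide, and the methyl ester, benzyl ether and stilbene tolerate anhydrous Cs2CO3 in dioxane.

Step 4
Reactants: 6 methyl 3-[3-(4-{(E)-2-[3-(benzyloxy)phenyl]ethenyl}phenoxy)-4-methoxyphenyl]propanoate
Product: 7 3-[3-(4-{(E)-2-[3-(benzyloxy)phenyl]ethenyl}phenoxy)-4-methoxyphenyl]propanal
Conditions: i-Bu2AlH (1.1 equiv), CH2Cl2, −78 °C; then MeOH, aq. potassium sodium tartrate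
Reagents that add atoms: none
Why: Partial reduction of a methyl ester with i-Bu2AlH, whose tetrahedral aluminium hemiacetal is stable at −78 °C until the quench; the alkene, aryl ethers and benzyl ether are untouched.

Step 5
Reactants: 7 3-[3-(4-{(E)-2-[3-(benzyloxy)phenyl]ethenyl}phenoxy)-4-methoxyphenyl]propanal; 8 1-(triphenylphosphoranylidene)propan-2-one
Product: 9 (3E)-6-[3-(4-{(E)-2-[3-(benzyloxy)phenyl]ethenyl}phenoxy)-4-methoxyphenyl]hex-3-en-2-one
Conditions: toluene, 80 °C
Reagents that add atoms: none
Why: Wittig olefination with a stabilised acyl ylide, which reacts cleanly with unhindered aliphatic aldehydes and gives the E-enone; no base is present that could enolise aldehyde 7.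

Step 6
Reactants: 9 (3E)-6-[3-(4-{(E)-2-[3-(benzyloxy)phenyl]ethenyl}phenoxy)-4-methoxyphenyl]hex-3-en-2-one; 10 diethyl malonate
Product: 14 5-{2-[3-(4-{(E)-2-[3-(benzyloxy)phenyl]ethenyl}phenoxy)-4-methoxyphenyl]ethyl}cyclohexane-1,3-dione, via Michael adduct diester 11 (not isolated), via cyclised keto ester 12 (not isolated), via dioxo carboxylic acid 13 (not isolated)
Conditions: NaOEt, EtOH–THF, reflux; then 2 M aq. NaOH, reflux; then HCl to pH 1, reflux
Reagents that add atoms: none
Why: Michael addition of sodiomalonate to the enone, intramolecular Claisen (Dieckmann-type) closure of the methyl ketone enolate onto one ester, then saponification and decarboxylation of the β-keto acid, the classical one-flask route to 5-substituted cyclohexane-1,3-diones; the centre of 11–13 is racemic and becomes non-stereogenic in symmetric 14.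

Step 7
Reactants: 14 5-{2-[3-(4-{(E)-2-[3-(benzyloxy)phenyl]ethenyl}phenoxy)-4-methoxyphenyl]ethyl}cyclohexane-1,3-dione
Product: 15 5-(2-{3-[4-(2-(3-hydroxyphenyl)ethyl)phenoxy]-4-methoxyphenyl}ethyl)cyclohexane-1,3-dione
Conditions: H2 (1 atm), 10% Pd/C, EtOAc–THF, rt
Reagents that add atoms: none
Why: Heterogeneous hydrogenation saturates the stilbene C=C and hydrogenolyses the aryl benzyl ether in one operation; the dione (largely enolised), the diaryl ether and the methyl ether are stable to H2 over palladium at room temperature and pressure.

Step 8
Reactants: 15 5-(2-{3-[4-(2-(3-hydroxyphenyl)ethyl)phenoxy]-4-methoxyphenyl}ethyl)cyclohexane-1,3-dione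
Product: 16 2-diazo-5-(2-{3-[4-(2-(3-hydroxyphenyl)ethyl)phenoxy]-4-methoxyphenyl}ethyl)cyclohexane-1,3-dione
Conditions: 4-acetamidobenzenesulfonyl azide, Et3N (1.1 equiv), MeCN, 0 °C to rt
Reagents that add atoms: 4-acetamidobenzenesulfonyl azide, CC(=O)Nc1ccc(cc1)S(=O)(=O)N=[N+]=[N-]
Why: Regitz diazo transfer; the acidic dione (pKa about 5) is the only site deprotonated by one equivalent of Et3N and attacks the terminal azide nitrogen, while the much less acidic phenol stays protonated and should not react.

Step 9
Reactants: 16 2-diazo-5-(2-{3-[4-(2-(3-hydroxyphenyl)ethyl)phenoxy]-4-methoxyphenyl}ethyl)cyclohexane-1,3-dione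
Product: 17 macrocyclic 2-aryloxy-3-hydroxycyclohex-2-en-1-one: 20-membered ring in which the ring B oxygen is bonded to C2 of the dearomatised ring A and C5 of that ring carries the CH2CH2 bridge to ring D (ring D as methyl ether; racemic)
Conditions: Rh2(OAc)4 (5 mol %), ClCH2CH2Cl, 4 Å molecular sieves, 80 °C, 16 added by syringe pump over 12 h (final ca. 1 mM)
Reagents that add atoms: none
Why: Rh2(OAc)4, a divalent rhodium dimer, adds to the diazo carbon and expels N2 to give an electrophilic acceptor/acceptor carbenoid at C2 of the dione. The ring B phenol oxygen adds to this carbon to give a rhodium-associated oxonium ylide, and a 1,2-proton shift followed by enolisation delivers the 2-aryloxy-3-hydroxy enone 17. The closest known reaction type is the Rh2(OAc)4-catalysed O–H insertion of cyclic 2-diazo-1,3-diketones with phenols and alcohols, and carbenoid O–H insertion is also an established way to close macrocyclic ethers and lactones from diazo esters; here the two are combined on a new substrate. The 20-membered ring is closed end to end by O–C bond formation at the carbenoid carbon, a macrocyclisation on which this ring size imposes no trajectory constraint and which slow addition to about 1 mM should keep unimolecular. No lasting stereocentre is created: C5 of the dione ring is stereogenic only in a given enol tautomer, the two tautomers are enantiomers, and the centre vanishes on aromatisation in step 12. The step needs chemoselectivity for the single O–H bond over arene addition at rings B–D, ylide formation at the ether oxygens, Wolff ring contraction, carbene dimerisation and insertion into water; the strong preference of acceptor/acceptor carbenoids for polar X–H bonds, the dry non-aromatic solvent, the moderate temperature and the high dilution should secure it. Regiochemistry is not an issue because 16 is symmetric about its C2–C5 axis, so the ether oxygen necessarily ends up para to the bridge.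

Step 10
Reactants: 17 macrocyclic 2-aryloxy-3-hydroxycyclohex-2-en-1-one
Product: 18 macrocyclic 2-aryloxy-3-(trifluoromethanesulfonyloxy)cyclohex-2-en-1-one (enol triflate of 17; racemic)
Conditions: Tf2O, Et3N, CH2Cl2, −78 to 0 °C
Reagents that add atoms: trifluoromethanesulfonic anhydride, O=S(=O)(OS(=O)(=O)C(F)(F)F)C(F)(F)F
Why: O-sulfonylation of a vinylogous acid, the standard preparation of β-triflyloxy enones from 1,3-diones; the two enol oxygens interconvert by tautomerism, so one racemic triflate should result, and 17 has no other hydroxyl.

Step 11
Reactants: 18 macrocyclic 2-aryloxy-3-(trifluoromethanesulfonyloxy)cyclohex-2-en-1-one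
Product: 19 macrocyclic 2-aryloxycyclohex-2-en-1-one: ring A as a cyclohex-2-enone with the ring B oxygen at C2 and the bridge to ring D at C5 (racemic)
Conditions: Pd(OAc)2 (5 mol %), PPh3 (10 mol %), HCO2H, Et3N, DMF, 60 °C
Reagents that add atoms: none
Why: Palladium-catalysed transfer hydrogenolysis of an enol triflate; zerovalent palladium inserts into the activated C–OTf bond, formate delivers hydride with loss of CO2, and reductive elimination forms the C–H bond, while enone and aryl ethers are not reduced under these conditions.

Step 12
Reactants: 19 macrocyclic 2-aryloxycyclohex-2-en-1-one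
Product: 20 ring D O-methyl ether of the target (ring A aromatic, with free OH ortho to the ring B ether oxygen)
Conditions: Pd(O2CCF3)2 (5 mol %), 2-(dimethylamino)pyridine (10 mol %), TsOH (20 mol %), O2 (1 atm), DMSO, 80 °C
Reagents that add atoms: none
Why: Aerobic dehydrogenation of a cyclohexenone to a phenol with a divalent palladium catalyst; a palladium enolate forms at C6, β-hydride elimination from C5 gives the 2,5-cyclohexadienone, which tautomerises to the phenol while O2 reoxidises the metal, so the C5 centre is destroyed and ring A emerges with OH at C1, OAr at C2 and the bridge at C5.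

Step 13
Reactants: 20 ring D O-methyl ether of the target
Product: 21 CNP0329842.0, the macrocyclic bis(bibenzyl) with free hydroxyls on rings A and D
Conditions: BBr3, CH2Cl2, −78 °C to rt; then H2O
Reagents that add atoms: none
Why: Lewis acid cleavage of an aryl methyl ether with BBr3 (O-complexation, bromide attack at methyl, hydrolysis of the aryl borate); diaryl ethers and bibenzyl bridges are inert to BBr3, so only the ring D methoxy group should react.

## Compound list

1 | 3-(3-hydroxy-4-methoxyphenyl)propanoic acid | COc1ccc(CCC(=O)O)cc1O | starting material
2 | methyl 3-(3-hydroxy-4-methoxyphenyl)propanoate | COC(=O)CCc1ccc(OC)c(O)c1 | intermediate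
3 | diethyl (4-bromobenzyl)phosphonate | CCOP(=O)(Cc1ccc(Br)cc1)OCC | starting material
4 | 3-(benzyloxy)benzaldehyde | O=Cc1cccc(OCc2ccccc2)c1 | starting material
5 | (E)-1-(benzyloxy)-3-[2-(4-bromophenyl)ethenyl]benzene | Brc1ccc(/C=C/c2cccc(OCc3ccccc3)c2)cc1 | intermediate
6 | methyl 3-[3-(4-{(E)-2-[3-(benzyloxy)phenyl]ethenyl}phenoxy)-4-methoxyphenyl]propanoate | COC(=O)CCc1ccc(OC)c(Oc2ccc(/C=C/c3cccc(OCc4ccccc4)c3)cc2)c1 | intermediate
7 | 3-[3-(4-{(E)-2-[3-(benzyloxy)phenyl]ethenyl}phenoxy)-4-methoxyphenyl]propanal | O=CCCc1ccc(OC)c(Oc2ccc(/C=C/c3cccc(OCc4ccccc4)c3)cc2)c1 | intermediate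
8 | 1-(triphenylphosphoranylidene)propan-2-one | CC(=O)C=P(c1ccccc1)(c1ccccc1)c1ccccc1 | starting material
9 | (3E)-6-[3-(4-{(E)-2-[3-(benzyloxy)phenyl]ethenyl}phenoxy)-4-methoxyphenyl]hex-3-en-2-one | CC(=O)/C=C/CCc1ccc(OC)c(Oc2ccc(/C=C/c3cccc(OCc4ccccc4)c3)cc2)c1 | intermediate
10 | diethyl malonate | CCOC(=O)CC(=O)OCC | starting material
11 | diethyl 2-{1-[3-(4-{(E)-2-[3-(benzyloxy)phenyl]ethenyl}phenoxy)-4-methoxyphenyl]-5-oxohexan-3-yl}malonate (racemic, one enantiomer drawn; not isolated) | CCOC(=O)C(C(=O)OCC)[C@@H](CC(C)=O)CCc1ccc(OC)c(Oc2ccc(/C=C/c3cccc(OCc4ccccc4)c3)cc2)c1 | intermediate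
12 | ethyl 6-{2-[3-(4-{(E)-2-[3-(benzyloxy)phenyl]ethenyl}phenoxy)-4-methoxyphenyl]ethyl}-2,4-dioxocyclohexane-1-carboxylate (racemic, trans isomer drawn, C1 epimerisable; present as its sodium enolate; not isolated) | CCOC(=O)[C@@H]1C(=O)CC(=O)C[C@H]1CCc1ccc(OC)c(Oc2ccc(/C=C/c3cccc(OCc4ccccc4)c3)cc2)c1 | intermediate
13 | 6-{2-[3-(4-{(E)-2-[3-(benzyloxy)phenyl]ethenyl}phenoxy)-4-methoxyphenyl]ethyl}-2,4-dioxocyclohexane-1-carboxylic acid (racemic, trans isomer drawn; not isolated) | OC(=O)[C@@H]1C(=O)CC(=O)C[C@H]1CCc1ccc(OC)c(Oc2ccc(/C=C/c3cccc(OCc4ccccc4)c3)cc2)c1 | intermediate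
14 | 5-{2-[3-(4-{(E)-2-[3-(benzyloxy)phenyl]ethenyl}phenoxy)-4-methoxyphenyl]ethyl}cyclohexane-1,3-dione | O=C1CC(CCc2ccc(OC)c(Oc3ccc(/C=C/c4cccc(OCc5ccccc5)c4)cc3)c2)CC(=O)C1 | intermediate
15 | 5-(2-{3-[4-(2-(3-hydroxyphenyl)ethyl)phenoxy]-4-methoxyphenyl}ethyl)cyclohexane-1,3-dione | O=C1CC(CCc2ccc(OC)c(Oc3ccc(CCc4cccc(O)c4)cc3)c2)CC(=O)C1 | intermediate
16 | 2-diazo-5-(2-{3-[4-(2-(3-hydroxyphenyl)ethyl)phenoxy]-4-methoxyphenyl}ethyl)cyclohexane-1,3-dione | [N-]=[N+]=C1C(=O)CC(CCc2ccc(OC)c(Oc3ccc(CCc4cccc(O)c4)cc3)c2)CC1=O | intermediate
17 | macrocyclic 2-aryloxy-3-hydroxycyclohex-2-en-1-one, ring D methyl ether (racemic, one enantiomer drawn; the enol tautomers interconvert the enantiomers) | O=C1C[C@H]2CC(O)=C1Oc1cccc(c1)CCc1ccc(cc1)Oc1cc(ccc1OC)CC2 | intermediate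
18 | macrocyclic 2-aryloxy-3-(trifluoromethanesulfonyloxy)cyclohex-2-en-1-one, ring D methyl ether (racemic, one enantiomer drawn) | O=C1C[C@H]2CC(OS(=O)(=O)C(F)(F)F)=C1Oc1cccc(c1)CCc1ccc(cc1)Oc1cc(ccc1OC)CC2 | intermediate
19 | macrocyclic 2-aryloxycyclohex-2-en-1-one, ring D methyl ether (racemic, one enantiomer drawn) | O=C1C[C@H]2CC=C1Oc1cccc(c1)CCc1ccc(cc1)Oc1cc(ccc1OC)CC2 | intermediate
20 | ring D O-methyl ether of the target (achiral) | Oc1cc2ccc1Oc1cccc(c1)CCc1ccc(cc1)Oc1cc(ccc1OC)CC2 | intermediate
21 | CNP0329842.0 (achiral) | Oc1cc2ccc1Oc1cccc(c1)CCc1ccc(cc1)Oc1cc(ccc1O)CC2 | target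

## Step count and least certain steps

Total: 13 steps. Longest linear sequence: 12 steps (from 1 through steps 1 and 3–13, or equally from 3 and 4 through steps 2–13).

**Step 9 (key step).** The carbenoid may be consumed before the distant phenol reaches it. Possible diversions are attack on the nearby ring D arene or its ether oxygens, insertion into adventitious water, and intermolecular O–H insertion to dimers and oligomers, since a 20-membered closure has little conformational bias. The fallback makes the same O–C(ring A) bond by nucleophilic instead of carbenoid chemistry; it sets out from 15 and rejoins the route at 19. Dione 15 is converted with EtOH and TsOH (water removed azeotropically) into the 3-ethoxy-5-substituted cyclohex-2-enone F1. Reduction with LiAlH4 and acidic hydrolysis (Stork–Danheiser transposition) give the 5-substituted cyclohex-2-enone F2. Alkaline H2O2 gives the 2,3-epoxy ketone F3. With Cs2CO3 in DMF under high dilution the ring B phenoxide should open the epoxide at the carbon next to the carbonyl, and loss of water gives 19 directly. This reserve closure is slower and basic, which is why it is not the first choice.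

**Step 12.** The aerobic dehydrogenation may stall, because the palladium enolate has to form at C6 of a macrocyclic α-aryloxy enone and the β-hydride elimination needs a syn C5–H. Prolonged heating under O2 risks oxidation at the benzylic positions. The fallback sets out from 19 and returns to 20. Kinetic enolisation with LiN(SiMe3)2 and Me3SiCl at −78 °C gives the 2-silyloxy-1,3-diene F4. Saegusa–Ito oxidation with stoichiometric Pd(OAc)2 in MeCN gives the cross-conjugated dienone, which tautomerises to 20.

**Step 11.** The β-triflyloxy enone may be hydrolysed back to the dione by the amine/formate medium, or the product enone may undergo conjugate reduction by the palladium hydride. The fallback sets out from 17 and returns to 19 without a triflate. Methylation of 17 with HC(OMe)3, MeOH and TsOH gives the methyl enol ether F5. 1,2-Reduction with i-Bu2AlH gives the allylic alcohol F6, and dilute HCl hydrolyses the enol ether with loss of water to the transposed enone 19 (Stork–Danheiser sequence).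

**Step 8.** If more base is present than the dione consumes, the phenoxide can react with the sulfonyl azide or couple with the diazo product, and conversion suffers. The fallback sets out from 15 and returns to 16 with the phenol masked during the diazo transfer. Silylation with t-BuMe2SiCl and imidazole should give the bis-silyl compound F7 (phenol and dione enol both silylated). The labile enol silyl group is lost in the acidic aqueous work-up to leave the phenol silyl ether F8. Diazo transfer as in step 8 gives the silylated diazo dione F9, and Bu4NF buffered with AcOH releases 16.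

**Step 3.** The ortho-methoxy phenoxide may couple sluggishly, and long heating with carbonate invites ester hydrolysis and reduction of the bromide. The fallback sets out from 5 and returns to 6 by an oxidative coupling at room temperature. Bromine–lithium exchange on 5 (n-BuLi, −78 °C), trapping with B(Oi-Pr)3 and hydrolysis give the stilbenylboronic acid F10. Chan–Lam coupling of F10 with phenol 2 (Cu(OAc)2, pyridine, 4 Å molecular sieves, air, CH2Cl2) gives 6.

## Further compounds

F1 | step 9 | 3-ethoxy-5-(2-{3-[4-(2-(3-hydroxyphenyl)ethyl)phenoxy]-4-methoxyphenyl}ethyl)cyclohex-2-en-1-one (racemic, one enantiomer drawn) | CCOC1=CC(=O)C[C@H](CCc2ccc(OC)c(Oc3ccc(CCc4cccc(O)c4)cc3)c2)C1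
F2 | step 9 | 5-(2-{3-[4-(2-(3-hydroxyphenyl)ethyl)phenoxy]-4-methoxyphenyl}ethyl)cyclohex-2-en-1-one (racemic, one enantiomer drawn) | O=C1C=CC[C@H](CCc2ccc(OC)c(Oc3ccc(CCc4cccc(O)c4)cc3)c2)C1
F3 | step 9 | 4-(2-{3-[4-(2-(3-hydroxyphenyl)ethyl)phenoxy]-4-methoxyphenyl}ethyl)-7-oxabicyclo[4.1.0]heptan-2-one (mixture of racemic diastereomers; all centres are lost later) | O=C1CC(CCc2ccc(OC)c(Oc3ccc(CCc4cccc(O)c4)cc3)c2)CC2OC12
F4 | step 12 | macrocyclic 2-aryloxy-1-(trimethylsilyloxy)cyclohexa-1,3-diene derived from 19 (silyloxy diene C1=C6 and C2=C3; racemic, one enantiomer drawn) | C[Si](C)(C)OC1=C[C@H]2CC=C1Oc1cccc(c1)CCc1ccc(cc1)Oc1cc(ccc1OC)CC2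
F5 | step 11 | macrocyclic 2-aryloxy-3-methoxycyclohex-2-en-1-one (methyl enol ether of 17; racemic, one enantiomer drawn) | O=C1C[C@H]2CC(OC)=C1Oc1cccc(c1)CCc1ccc(cc1)Oc1cc(ccc1OC)CC2
F6 | step 11 | macrocyclic 2-aryloxy-3-methoxycyclohex-2-en-1-ol (racemic; carbinol configuration not fixed) | OC1C[C@H]2CC(OC)=C1Oc1cccc(c1)CCc1ccc(cc1)Oc1cc(ccc1OC)CC2
F7 | step 8 | 3-(tert-butyldimethylsilyloxy)-5-(2-{3-[4-(2-(3-(tert-butyldimethylsilyloxy)phenyl)ethyl)phenoxy]-4-methoxyphenyl}ethyl)cyclohex-2-en-1-one (racemic; not isolated) | CC(C)(C)[Si](C)(C)OC1=CC(=O)CC(CCc2ccc(OC)c(Oc3ccc(CCc4cccc(O[Si](C)(C)C(C)(C)C)c4)cc3)c2)C1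
F8 | step 8 | 5-(2-{3-[4-(2-(3-(tert-butyldimethylsilyloxy)phenyl)ethyl)phenoxy]-4-methoxyphenyl}ethyl)cyclohexane-1,3-dione | CC(C)(C)[Si](C)(C)Oc1cccc(CCc2ccc(Oc3cc(CCC4CC(=O)CC(=O)C4)ccc3OC)cc2)c1
F9 | step 8 | 2-diazo-5-(2-{3-[4-(2-(3-(tert-butyldimethylsilyloxy)phenyl)ethyl)phenoxy]-4-methoxyphenyl}ethyl)cyclohexane-1,3-dione | CC(C)(C)[Si](C)(C)Oc1cccc(CCc2ccc(Oc3cc(CCC4CC(=O)C(=[N+]=[N-])C(=O)C4)ccc3OC)cc2)c1
F10 | step 3 | (4-{(E)-2-[3-(benzyloxy)phenyl]ethenyl}phenyl)boronic acid | OB(O)c1ccc(/C=C/c2cccc(OCc3ccccc3)c2)cc1
A1 | alternative 1 | 2-{4-[2-(3-(benzyloxy)phenyl)ethyl]phenoxy}-4-[2-(4-bromo-3-methoxyphenyl)ethyl]phenol | Oc1ccc(CCc2ccc(Br)c(OC)c2)cc1Oc1ccc(CCc2cccc(OCc3ccccc3)c2)cc1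
A2 | alternative 1 | 1-{4-[2-(3-(benzyloxy)phenyl)ethyl]phenoxy}propan-2-one | CC(=O)COc1ccc(CCc2cccc(OCc3ccccc3)c2)cc1
A3 | alternative 1 | 2-[2-(4-bromo-3-methoxyphenyl)ethyl]prop-2-enal | C=C(CCc1ccc(Br)c(OC)c1)C=O
A4 | alternative 2 | macrocyclic benzylic ketone with free ring D hydroxyl and ring A methyl ether | COc1cc2ccc1Oc1cccc(c1)CCc1ccc(cc1)Oc1cc(ccc1O)C(=O)C2
A5 | alternative 2 | 20-membered aryl ester (macrolactone) of the ring A arylacetic acid with the ring D 2-aryloxyphenol | COc1cc2ccc1Oc1cccc(c1)CCc1ccc(cc1)Oc1ccccc1OC(=O)C2
A6 | alternative 3 | trihalogenated macrocycle, ring A methyl ether | COc1cc2ccc1Oc1cccc(c1)CCc1cc(Cl)c(c(Cl)c1)Oc1cc(cc(Br)c1O)CC2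
A7 | alternative 3 | seco-bisphenol with 3,5-dibromo-4-hydroxyphenyl ring D and 3,5-dichloro-4-hydroxyphenyl ring C | COc1cc(CCc2cc(Br)c(O)c(Br)c2)ccc1Oc1cccc(CCc2cc(Cl)c(O)c(Cl)c2)c1
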